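## Structural features

The target is a ten-membered lactone (an oxecin-2-one; O1, C2 carbonyl, C3 to C10 in the ring, propyl C11–C13 on C10) with one E double bond, C6=C7, inside the ring. It has four stereocentres: C3 (R), which carries the acyloxy group next to the lactone carbonyl, and the contiguous triad C8 (R), C9 (S), C10 (R). In the triad C8/C9 are threo and C9/C10 erythro; C8 is allylic and C10 is the lactone carbinol. The C3 oxygen is esterified by (E,E)-muconic acid, whose second carboxyl is free. Fragile elements are the α-acyloxy lactone (base brings epimerisation, acyl shift or ring opening), the doubly conjugated half-ester (a Michael acceptor), the allylic 8,9-diol (ionisation, acyl migration) and the medium ring itself (strain, slow closure). The real difficulty is to place the C8 carbinol threo to C9 beside an E alkene and then to close the ring through the hindered C10 hydroxyl while the oxygens at C3, C8 and C9 are told apart. The key step uses the O–C9–C8–C7=C6 array: the allylic C8–O bond trans to the C9–O bond is the 1,3-transposed form of a C6 oxygen on a C7=C8 alkene, so a C6 carbonate can be turned into the C8/C9 cyclic carbonate and the E C6=C7 bond in one operation.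

## Logic of the disconnections

**34 to 33.** No skeletal bond is cut. The 8,9-diol is masked as an isopropylidene acetal and the free carboxyl as a tert-butyl ester, so that one acid treatment unveils both. The demand is an acid step mild enough for the C3 ester, the lactone and the allylic diol.

**33 to 29 and 31.** The C3–O acyl bond is cut. The dienoate half-ester is the most base- and nucleophile-sensitive part, so it is attached last. 31 comes from 30 by mono-esterification. The forward step must acylate a hindered α-hydroxy lactone without epimerising C3.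

**29 to 28 to 26.** The O1–C2 lactone bond is cut after the C3 oxygen is put back under a silyl group. This opens the ring to a seco acid in which only the C10 hydroxyl is free. The forward step is a ten-membered closure under high dilution.

**26 to 25 to 24 to 23 to 22.** Only protecting groups change: acid from methyl ester, C10 hydroxyl from its benzyl-type ether, acetal from diol, diol from cyclic carbonate. The carbonate is exchanged because it would not survive ester hydrolysis and could not be removed at the end beside the C3 acyl group. The carbonate cleavage must leave the C2 ester and the C3 silyl ether alone; methanolysis is degenerate for a methyl ester.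

**22 to 21.** The C8–O bond and the carbonate ring are cut, the alkene is moved from C6=C7 to C7=C8, and the oxygen is placed on C6 as a methyl carbonate. This removes the C8 stereocentre and the need for a defined alkene geometry. The forward step must attack C8 and not C6, give the E alkene, and set C8 trans to C9.

**21 to 20 to 19 to 8, 15 and 16.** The Z alkene comes from an alkyne, the C9 hydroxyl from a silyl ether, and the C6–C7 bond and the C6–O carbonate bond are cut together. The result is two fragments of similar size, each with its own stereocentres. The forward step must add an acetylide to an aldehyde that also carries an ester, and trap the alkoxide before it lactonises onto C2. The C9 silyl group must come off while the C3 silyl group stays.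

**8 to 6 and 7, then 4, 3, 2, 1.** The alkyne carbon C7 is removed (one-carbon homologation of an aldehyde), the C10–O ether bond is cut back to an epoxide, and the epoxide to an allylic alcohol. Both carbinol centres thus come from one catalytic asymmetric step. The epoxide must be opened at the carbon remote from the hydroxymethyl group, with inversion.

**15 to 14 to 12 to 11 to 9 and 10.** The aldehyde is traced to a terminal alkene and the C4–C5 bond is cut to a three-carbon epoxy ester and a vinyl nucleophile. C3 comes from the chiral pool and the two ends of the C2–C6 unit are different from the start.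

## Other disconnections considered

**Alternative 1:** The C2–C3 bond and the C3–O acyl bond are cut together, leading to the C3 aldehyde A2, the half-ester 31 and the convertible isocyanide A3. Forward, a chiral phosphoric acid would join the three in a Passerini reaction to the α-acyloxy anilide A1, with C3 set by the catalyst.
- In favour: one step forms two bonds and a stereocentre, and no protecting group is needed on C3.
- Against: A2 still needs the C8–C10 triad and the E alkene, so a step like the palladium transposition is still required upstream. The anilide must be activated by acid (indole formation) and lactonised with the muconate already next to the reacting carbonyl, which invites acyl shift and threatens the acetal and silyl ether. Catalyst control with an unbranched aldehyde and a conjugated acid is less assured than a pool-derived centre.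
- Comparison: on step economy at the C3 end this alternative is the better plan (it saves the desilylation and late acylation). On structure it is equal, since it solves only C3. On mechanism the chosen plan is safer, because ring closure goes through an ordinary seco acid.

**Alternative 2:** The C2–C7 bond of a six-membered carbocycle is restored, so the ten-membered ring derives from the bicyclic stannyl lactol A5. Forward, Pb(OAc)4 would oxidise the lactol, the C2–C7 bond would break with loss of the tributylstannyl group from C6, and the 3-deoxy lactone A4 would form with the E alkene.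
- In favour: no macrolactonisation and no high dilution, and the alkene geometry follows from the trans arrangement of tin and side chain.
- Against: the product lacks the C3 oxygen, which would have to be introduced by enolate oxidation of a medium-ring lactone with facial selectivity left to ring conformation. Building A5 needs control of C6/C7 and of the triad through an aldol on the ring. Tin and lead are used in stoichiometric amounts.
- Comparison: on ring formation this alternative is the equal or the better of the chosen plan. On structure the chosen plan is better, since it sets all four centres before ring closure. Step economy is expected to be similar or worse.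

**Alternative 3:** The C7–C8 bond is cut, leading to the ester-linked iodo aldehyde A7. Forward, CrCl2 with catalytic NiCl2 would convert the E vinyl iodide into an alkenylchromium species that adds to the C8 aldehyde and closes the ring to A6.
- In favour: the two halves are joined by a simple esterification, and ring closure is a C–C bond formation at an unhindered aldehyde, chemoselective beside esters. The E geometry is fixed in the iodide, and C8 needs no carbonate or acetal exchange.
- Against: the C8 configuration rests on substrate control. For an α-silyloxy aldehyde the usual non-chelated model predicts the 8,9-erythro carbinol, while the target needs threo. Excess of a toxic chromium salt is needed.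
- Comparison: on step economy and on ease of ring closure this alternative is the equal or the better plan. On mechanism the chosen plan is more secure at C8, because the trans ring preference does not depend on the conformation of a closing macrocycle.

Key step: step 13

**Remarks on the chemistry**
- TBS = tert-butyldimethylsilyl, TES = triethylsilyl, PMB = 4-methoxybenzyl. The text uses lactone numbering (C2–C13); in the dodecanoate names C5 is lactone C6, C8 is C9 and C9 is C10.
- C6 of 19, 20 and 21 is a mixture of both epimers and is left undefined in their SMILES. No configurational error was found in the key-step structures: the 6S epimer is the one that reaches 22 by direct double inversion.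
- A 2-hydroxyglutarate from D-glutamic acid would also supply C2–C6, but telling its two carboxyl groups apart in the sense needed (C2 kept as ester, C6 reduced) costs more steps than the glycidate entry used here.

## Route

Step 1
Reactants: 1 (E)-hex-2-en-1-ol
Product: 2 [(2S,3S)-3-propyloxiran-2-yl]methanol
Conditions: Ti(OiPr)4 (5 mol %), L-(+)-diethyl tartrate (6 mol %), t-BuOOH, 4 Å MS, CH2Cl2, −20 °C
Reagents that add atoms: tert-butyl hydroperoxide, CC(C)(C)OO
Why: Sharpless asymmetric epoxidation of a trans allylic alcohol; the L-(+)-tartrate ligand directs oxygen to the face that gives the (2S,3S)-epoxide, which later becomes C9 and C10.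

Step 2
Reactants: 2 [(2S,3S)-3-propyloxiran-2-yl]methanol
Product: 3 (2S,3R)-3-[(4-methoxybenzyl)oxy]hexane-1,2-diol
Conditions: Ti(OiPr)4 (1.5 equiv) pre-mixed with 4-methoxybenzyl alcohol (6 equiv) and freed of i-PrOH in vacuo, toluene, 60 °C; aq. tartaric acid work-up
Reagents that add atoms: 4-methoxybenzyl alcohol, COc1ccc(CO)cc1
Why: Titanium-alkoxide-mediated opening of a 2,3-epoxy alcohol; the epoxy alkoxide is bound to titanium and the alcohol attacks C3 with inversion, so C3 becomes R (erythro to C2) and the future C10 ether is installed directly.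

Step 3
Reactants: 3 (2S,3R)-3-[(4-methoxybenzyl)oxy]hexane-1,2-diol
Product: 4 (2S,3R)-3-[(4-methoxybenzyl)oxy]-1,2-bis[(triethylsilyl)oxy]hexane
Conditions: TESCl (2.4 equiv), imidazole, DMF, 0 °C to rt
Reagents that add atoms: chlorotriethylsilane, CC[Si](Cl)(CC)CC
Why: Standard silylation of both hydroxyls; the primary silyl ether can then be oxidised selectively and the secondary one serves as the temporary C9 protection.

Step 4
Reactants: 4 (2S,3R)-3-[(4-methoxybenzyl)oxy]-1,2-bis[(triethylsilyl)oxy]hexane
Product: 6 (2R,3R)-3-[(4-methoxybenzyl)oxy]-2-[(triethylsilyl)oxy]hexanal, via alkoxysulfonium chloride 5 (not isolated)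
Conditions: (COCl)2, DMSO, CH2Cl2, −78 to −40 °C; then Et3N, −78 °C to rt
Reagents that add atoms: none
Why: Swern oxidation applied directly to a primary TES ether; the chlorosulfonium reagent cleaves only the unhindered primary Si–O bond to give salt 5, which collapses to the aldehyde on addition of Et3N, while the secondary TES ether and the α-centre are kept by the low temperature.

Step 5
Reactants: 6 (2R,3R)-3-[(4-methoxybenzyl)oxy]-2-[(triethylsilyl)oxy]hexanal; 7 dimethyl (1-diazo-2-oxopropyl)phosphonate
Product: 8 (3S,4R)-4-[(4-methoxybenzyl)oxy]-3-[(triethylsilyl)oxy]hept-1-yne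
Conditions: K2CO3, MeOH, 0 °C to rt
Reagents that add atoms: none
Why: Seyferth–Gilbert homologation in the Ohira–Bestmann form; methanolysis of 7 gives the diazomethylphosphonate anion, which adds to the aldehyde, loses dimethyl phosphate and N2, and the carbene rearranges to the terminal alkyne (C7), the mild base sparing the α-silyloxy centre.

Step 6
Reactants: 9 methyl (2R)-oxirane-2-carboxylate; 10 vinylmagnesium bromide
Product: 11 methyl (2R)-2-hydroxypent-4-enoate
Conditions: CuI (10 mol %), THF, −78 to −40 °C; aq. NH4Cl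
Reagents that add atoms: none
Why: Copper-catalysed Grignard opening of a terminal epoxide at the unsubstituted carbon forms the C4–C5 bond; the stereocentre is not touched (2R retained, the later C3) and the low temperature protects the ester.

Step 7
Reactants: 11 methyl (2R)-2-hydroxypent-4-enoate
Product: 12 methyl (2R)-2-[(tert-butyldimethylsilyl)oxy]pent-4-enoate
Conditions: TBSCl, imidazole, DMF, rt
Reagents that add atoms: tert-butylchlorodimethylsilane, CC(C)(C)[Si](C)(C)Cl
Why: Standard silylation; the TBS ether at C3 is more robust than the TES ether at C9, which allows the later selective desilylation.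

Step 8
Reactants: 12 methyl (2R)-2-[(tert-butyldimethylsilyl)oxy]pent-4-enoate
Product: 14 methyl (2R)-2-[(tert-butyldimethylsilyl)oxy]-5-hydroxypentanoate, via B-alkyl-9-borabicyclononane 13 (not isolated)
Conditions: 9-BBN, THF, 0 °C to rt; then 30 % H2O2, aq. NaOAc, 0 °C to rt
Reagents that add atoms: hydrogen peroxide, OO
Why: Anti-Markovnikov hydroboration–oxidation of the terminal alkene; 9-BBN leaves the ester alone and the buffered oxidation avoids ester hydrolysis and lactonisation.

Step 9
Reactants: 14 methyl (2R)-2-[(tert-butyldimethylsilyl)oxy]-5-hydroxypentanoate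
Product: 15 methyl (2R)-2-[(tert-butyldimethylsilyl)oxy]-5-oxopentanoate
Conditions: Dess–Martin periodinane, CH2Cl2, 0 °C to rt
Reagents that add atoms: none
Why: Dess–Martin oxidation of a primary alcohol under near-neutral conditions gives the C6 aldehyde without touching the silyl ether or the α-centre.

Step 10
Reactants: 8 (3S,4R)-4-[(4-methoxybenzyl)oxy]-3-[(triethylsilyl)oxy]hept-1-yne; 15 methyl (2R)-2-[(tert-butyldimethylsilyl)oxy]-5-oxopentanoate; 16 methyl chloroformate
Product: 19 methyl (2R,8S,9R)-2-[(tert-butyldimethylsilyl)oxy]-5-[(methoxycarbonyl)oxy]-9-[(4-methoxybenzyl)oxy]-8-[(triethylsilyl)oxy]dodec-6-ynoate (both C5 epimers), via lithium acetylide 17 (not isolated), via lithium alkoxide 18 (not isolated)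
Conditions: 8, n-BuLi, THF, −78 °C; 15, −78 °C; then ClCO2Me, −78 to 0 °C
Reagents that add atoms: none
Why: Acetylide addition to an aldehyde is far faster than attack on the hindered α-silyloxy ester at −78 °C, and the alkoxide 18 is acylated in the same flask before it can lactonise onto C2; the new C6 centre is formed without control, which the key step is designed to absorb.

Step 11
Reactants: 19 methyl (2R,8S,9R)-2-[(tert-butyldimethylsilyl)oxy]-5-[(methoxycarbonyl)oxy]-9-[(4-methoxybenzyl)oxy]-8-[(triethylsilyl)oxy]dodec-6-ynoate (both C5 epimers)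
Product: 20 methyl (2R,8S,9R)-2-[(tert-butyldimethylsilyl)oxy]-8-hydroxy-5-[(methoxycarbonyl)oxy]-9-[(4-methoxybenzyl)oxy]dodec-6-ynoate (both C5 epimers)
Conditions: PPTS (0.2 equiv), MeOH, 0 °C to rt
Reagents that add atoms: none
Why: Acid-catalysed methanolysis removes the TES ether much faster than the bulkier TBS ether α to the ester; the carbonate and the PMB ether are stable to weak acid.

Step 12
Reactants: 20 methyl (2R,8S,9R)-2-[(tert-butyldimethylsilyl)oxy]-8-hydroxy-5-[(methoxycarbonyl)oxy]-9-[(4-methoxybenzyl)oxy]dodec-6-ynoate (both C5 epimers)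
Product: 21 methyl (2R,6Z,8S,9R)-2-[(tert-butyldimethylsilyl)oxy]-8-hydroxy-5-[(methoxycarbonyl)oxy]-9-[(4-methoxybenzyl)oxy]dodec-6-enoate (both C5 epimers)
Conditions: H2 (1 atm), Pd/CaCO3 poisoned with Pb(OAc)2 (Lindlar catalyst), quinoline, EtOAc, rt
Reagents that add atoms: none
Why: Lindlar semi-hydrogenation adds hydrogen syn to the alkyne and stops at the Z alkene; the poisoned catalyst does not cleave the benzylic ether or the allylic carbonate.

Step 13
Reactants: 21 methyl (2R,6Z,8S,9R)-2-[(tert-butyldimethylsilyl)oxy]-8-hydroxy-5-[(methoxycarbonyl)oxy]-9-[(4-methoxybenzyl)oxy]dodec-6-enoate (both C5 epimers)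
Product: 22 methyl (2R,5E)-2-[(tert-butyldimethylsilyl)oxy]-6-{(4R,5R)-5-[(1R)-1-[(4-methoxybenzyl)oxy]butyl]-2-oxo-1,3-dioxolan-4-yl}hex-5-enoate
Conditions: Pd2(dba)3·CHCl3 (5 mol %), dppe (20 mol %), 1,4-dioxane, 50 °C, sealed tube
Reagents that add atoms: none
Why: Zerovalent palladium with dppe ionises the C6 methyl carbonate with inversion to a cationic C6–C8 π-allyl complex, and the methyl carbonate anion breaks down to CO2 and methoxide, which deprotonates the C9 hydroxyl (methanol is lost). The C9 alkoxide takes up the CO2 held in the closed vessel and the carbonate oxygen attacks C8 anti to palladium in a 5-exo closure onto the allyl terminus, forming the C8–O bond and the 1,3-dioxolan-2-one; the seven-membered closure at C6 should not compete. The closest known reaction type is the palladium-catalysed CO2 elimination–fixation of 4-(methoxycarbonyloxy)but-2-en-1-ols to 4-vinyl cyclic carbonates. The cis-configured allyl from the Z alkene relaxes by η3–η1–η3 isomerisation to the syn,syn form, so C5 ends trans to C8 and the C6=C7 bond is E. The new C8 centre is controlled by C9: the 6S epimer reaches the 8R trans carbonate directly by double inversion, whereas the 6R epimer should first give E-cis or Z-trans isomers, which are themselves allylic carbonates, re-ionise, and cross over by exchange of zerovalent palladium on the allyl face, so that the mixture should drain to the most stable trans-4,5-disubstituted E isomer. The step needs attack at C8 over C6 (ring size), E geometry (syn allyl), the 8R configuration (trans ring preference under the fixed C9 centre) and retention of CO2 over decarboxylative closure to a dihydrofuran or β-hydride loss (closed vessel). The ester, the ethers and the C3 and C10 centres are spectators.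

Step 14
Reactants: 22 methyl (2R,5E)-2-[(tert-butyldimethylsilyl)oxy]-6-{(4R,5R)-5-[(1R)-1-[(4-methoxybenzyl)oxy]butyl]-2-oxo-1,3-dioxolan-4-yl}hex-5-enoate
Product: 23 methyl (2R,5E,7R,8S,9R)-2-[(tert-butyldimethylsilyl)oxy]-7,8-dihydroxy-9-[(4-methoxybenzyl)oxy]dodec-5-enoate
Conditions: K2CO3 (0.5 equiv), MeOH, 0 °C to rt
Reagents that add atoms: none
Why: Base-catalysed transesterification of the cyclic carbonate with methanol (acyl–oxygen cleavage, so C8 and C9 keep their configuration) releases the diol and dimethyl carbonate; exchange at the methyl ester is degenerate.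

Step 15
Reactants: 23 methyl (2R,5E,7R,8S,9R)-2-[(tert-butyldimethylsilyl)oxy]-7,8-dihydroxy-9-[(4-methoxybenzyl)oxy]dodec-5-enoate
Product: 24 methyl (2R,5E)-2-[(tert-butyldimethylsilyl)oxy]-6-{(4R,5R)-5-[(1R)-1-[(4-methoxybenzyl)oxy]butyl]-2,2-dimethyl-1,3-dioxolan-4-yl}hex-5-enoate
Conditions: Me2C(OMe)2, PPTS (10 mol %), CH2Cl2, rt
Reagents that add atoms: 2,2-dimethoxypropane, COC(C)(C)OC
Why: Acid-catalysed acetal exchange gives the trans-dioxolane of the threo diol; this acid-labile group replaces the base-labile carbonate and can be removed at the end beside the C3 ester.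

Step 16
Reactants: 24 methyl (2R,5E)-2-[(tert-butyldimethylsilyl)oxy]-6-{(4R,5R)-5-[(1R)-1-[(4-methoxybenzyl)oxy]butyl]-2,2-dimethyl-1,3-dioxolan-4-yl}hex-5-enoate
Product: 25 methyl (2R,5E)-2-[(tert-butyldimethylsilyl)oxy]-6-{(4R,5R)-5-[(1R)-1-hydroxybutyl]-2,2-dimethyl-1,3-dioxolan-4-yl}hex-5-enoate
Conditions: DDQ, CH2Cl2/pH 7 buffer (10:1), 0 °C to rt
Reagents that add atoms: none
Why: Oxidative cleavage of the PMB ether (benzylic hydride abstraction, hydrolysis of the oxocarbenium ion) frees only the C10 hydroxyl; the alkene, acetal, silyl ether and ester are inert to buffered DDQ.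

Step 17
Reactants: 25 methyl (2R,5E)-2-[(tert-butyldimethylsilyl)oxy]-6-{(4R,5R)-5-[(1R)-1-hydroxybutyl]-2,2-dimethyl-1,3-dioxolan-4-yl}hex-5-enoate
Product: 26 (2R,5E)-2-[(tert-butyldimethylsilyl)oxy]-6-{(4R,5R)-5-[(1R)-1-hydroxybutyl]-2,2-dimethyl-1,3-dioxolan-4-yl}hex-5-enoic acid
Conditions: LiOH·H2O, THF/MeOH/H2O (3:1:1), 0 °C to rt; 0.5 M HCl to pH 4 at 0 °C
Reagents that add atoms: lithium hydroxide, [Li+].[OH-]
Why: Saponification of the methyl ester; the α-silyloxy centre is only weakly acidic and should not epimerise in cold aqueous hydroxide, and the acetal survives the brief cold acidification.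

Step 18
Reactants: 26 (2R,5E)-2-[(tert-butyldimethylsilyl)oxy]-6-{(4R,5R)-5-[(1R)-1-hydroxybutyl]-2,2-dimethyl-1,3-dioxolan-4-yl}hex-5-enoic acid
Product: 28 (3R,6E,8R,9R,10R)-3-[(tert-butyldimethylsilyl)oxy]-8,9-(isopropylidenedioxy)-10-propyl-3,4,5,8,9,10-hexahydro-2H-oxecin-2-one, via mixed anhydride 27 (not isolated)
Conditions: 2-methyl-6-nitrobenzoic anhydride, DMAP, toluene (about 1 mM), rt to 40 °C, 26 added by syringe pump over 12 h
Reagents that add atoms: none
Why: Shiina macrolactonisation; the aromatic anhydride converts the acid into mixed anhydride 27, DMAP transfers the acyl group to the only free hydroxyl (C10), and high dilution favours the ten-membered ring (10-exo-trig acyl substitution) over oligomers, with no stereocentre touched.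

Step 19
Reactants: 28 (3R,6E,8R,9R,10R)-3-[(tert-butyldimethylsilyl)oxy]-8,9-(isopropylidenedioxy)-10-propyl-3,4,5,8,9,10-hexahydro-2H-oxecin-2-one
Product: 29 (3R,6E,8R,9R,10R)-3-hydroxy-8,9-(isopropylidenedioxy)-10-propyl-3,4,5,8,9,10-hexahydro-2H-oxecin-2-one
Conditions: HF·pyridine, pyridine, THF, 0 °C to rt
Reagents that add atoms: none
Why: Buffered fluoride cleavage of the TBS ether; the non-basic medium avoids opening or epimerising the α-hydroxy lactone and leaves the acetal in place.

Step 20
Reactants: 30 (2E,4E)-hexa-2,4-dienedioic acid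
Product: 31 (2E,4E)-6-tert-butoxy-6-oxohexa-2,4-dienoic acid
Conditions: 30 (2 equiv), tert-butyl 2,2,2-trichloroacetimidate (1 equiv), THF, 50 °C; monoester separated from neutral diester and from insoluble diacid
Reagents that add atoms: tert-butyl 2,2,2-trichloroacetimidate, CC(C)(C)OC(=N)C(Cl)(Cl)Cl
Why: Acid-promoted tert-butyl transfer from the imidate to a carboxylic acid; with the diacid in excess the half-ester should dominate and is separable by its solubility and acidity.

Step 21
Reactants: 29 (3R,6E,8R,9R,10R)-3-hydroxy-8,9-(isopropylidenedioxy)-10-propyl-3,4,5,8,9,10-hexahydro-2H-oxecin-2-one; 31 (2E,4E)-6-tert-butoxy-6-oxohexa-2,4-dienoic acid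
Product: 33 tert-butyl (3R,6E,8R,9R,10R)-8,9-(isopropylidenedioxy)-2-oxo-10-propyl-3,4,5,8,9,10-hexahydro-2H-oxecin-3-yl (2E,4E)-hexa-2,4-dienedioate, via O-acylisourea 32 (not isolated)
Conditions: EDC·HCl, DMAP (0.2 equiv), CH2Cl2, 0 °C to rt
Reagents that add atoms: none
Why: Steglich esterification; the carbodiimide activates 31 as O-acylisourea 32 and DMAP passes the acyl group to the C3 hydroxyl under conditions too mild to epimerise C3 or isomerise the diene.

Step 22
Reactants: 33 tert-butyl (3R,6E,8R,9R,10R)-8,9-(isopropylidenedioxy)-2-oxo-10-propyl-3,4,5,8,9,10-hexahydro-2H-oxecin-3-yl (2E,4E)-hexa-2,4-dienedioate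
Product: 34 (2E,4E)-6-{[(3R,6E,8R,9S,10R)-8,9-dihydroxy-2-oxo-10-propyl-3,4,5,8,9,10-hexahydro-2H-oxecin-3-yl]oxy}-6-oxohexa-2,4-dienoic acid
Conditions: TFA/CH2Cl2/H2O (10:10:1), 0 °C to rt
Reagents that add atoms: none
Why: Aqueous trifluoroacetic acid hydrolyses the acetal and cleaves the tert-butyl ester by alkyl–oxygen fission in one operation; the conjugated half-ester and the lactone are stable to acid, and water suppresses trifluoroacetylation of the diol.

## Compound list

1 | (E)-hex-2-en-1-ol | CCC/C=C/CO | starting material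
2 | [(2S,3S)-3-propyloxiran-2-yl]methanol | CCC[C@@H]1O[C@H]1CO | intermediate
3 | (2S,3R)-3-[(4-methoxybenzyl)oxy]hexane-1,2-diol | OC[C@H](O)[C@H](OCc1ccc(OC)cc1)CCC | intermediate
4 | (2S,3R)-3-[(4-methoxybenzyl)oxy]-1,2-bis[(triethylsilyl)oxy]hexane | CC[Si](CC)(CC)OC[C@H](O[Si](CC)(CC)CC)[C@H](OCc1ccc(OC)cc1)CCC | intermediate
5 | alkoxysulfonium chloride from 4 (dimethylsulfonium on O1) | C[S+](C)OC[C@H](O[Si](CC)(CC)CC)[C@H](OCc1ccc(OC)cc1)CCC.[Cl-] | intermediate (not isolated)
6 | (2R,3R)-3-[(4-methoxybenzyl)oxy]-2-[(triethylsilyl)oxy]hexanal | O=C[C@H](O[Si](CC)(CC)CC)[C@H](OCc1ccc(OC)cc1)CCC | intermediate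
7 | dimethyl (1-diazo-2-oxopropyl)phosphonate | CC(=O)C(=[N+]=[N-])P(=O)(OC)OC | starting material
8 | (3S,4R)-4-[(4-methoxybenzyl)oxy]-3-[(triethylsilyl)oxy]hept-1-yne | C#C[C@H](O[Si](CC)(CC)CC)[C@H](OCc1ccc(OC)cc1)CCC | intermediate
9 | methyl (2R)-oxirane-2-carboxylate | COC(=O)[C@H]1CO1 | starting material
10 | vinylmagnesium bromide | C=C[Mg]Br | starting material
11 | methyl (2R)-2-hydroxypent-4-enoate | COC(=O)[C@H](O)CC=C | intermediate
12 | methyl (2R)-2-[(tert-butyldimethylsilyl)oxy]pent-4-enoate | COC(=O)[C@H](O[Si](C)(C)C(C)(C)C)CC=C | intermediate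
13 | B-alkyl-9-borabicyclononane from 12 (boron on C5) | COC(=O)[C@H](O[Si](C)(C)C(C)(C)C)CCCB1C2CCCC1CCC2 | intermediate (not isolated)
14 | methyl (2R)-2-[(tert-butyldimethylsilyl)oxy]-5-hydroxypentanoate | COC(=O)[C@H](O[Si](C)(C)C(C)(C)C)CCCO | intermediate
15 | methyl (2R)-2-[(tert-butyldimethylsilyl)oxy]-5-oxopentanoate | COC(=O)[C@H](O[Si](C)(C)C(C)(C)C)CCC=O | intermediate
16 | methyl chloroformate | COC(=O)Cl | starting material
17 | lithium acetylide of 8 | [Li]C#C[C@H](O[Si](CC)(CC)CC)[C@H](OCc1ccc(OC)cc1)CCC | intermediate (not isolated)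
18 | lithium C5 alkoxide of the dodec-6-ynoate (both C5 epimers) | COC(=O)[C@H](O[Si](C)(C)C(C)(C)C)CCC(O[Li])C#C[C@H](O[Si](CC)(CC)CC)[C@H](OCc1ccc(OC)cc1)CCC | intermediate (not isolated)
19 | methyl (2R,8S,9R)-2-[(tert-butyldimethylsilyl)oxy]-5-[(methoxycarbonyl)oxy]-9-[(4-methoxybenzyl)oxy]-8-[(triethylsilyl)oxy]dodec-6-ynoate (both C5 epimers) | COC(=O)[C@H](O[Si](C)(C)C(C)(C)C)CCC(OC(=O)OC)C#C[C@H](O[Si](CC)(CC)CC)[C@H](OCc1ccc(OC)cc1)CCC | intermediate
20 | methyl (2R,8S,9R)-2-[(tert-butyldimethylsilyl)oxy]-8-hydroxy-5-[(methoxycarbonyl)oxy]-9-[(4-methoxybenzyl)oxy]dodec-6-ynoate (both C5 epimers) | COC(=O)[C@H](O[Si](C)(C)C(C)(C)C)CCC(OC(=O)OC)C#C[C@H](O)[C@H](OCc1ccc(OC)cc1)CCC | intermediate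
21 | methyl (2R,6Z,8S,9R)-2-[(tert-butyldimethylsilyl)oxy]-8-hydroxy-5-[(methoxycarbonyl)oxy]-9-[(4-methoxybenzyl)oxy]dodec-6-enoate (both C5 epimers) | COC(=O)[C@H](O[Si](C)(C)C(C)(C)C)CCC(OC(=O)OC)/C=C\[C@H](O)[C@H](OCc1ccc(OC)cc1)CCC | intermediate
22 | methyl (2R,5E)-2-[(tert-butyldimethylsilyl)oxy]-6-{(4R,5R)-5-[(1R)-1-[(4-methoxybenzyl)oxy]butyl]-2-oxo-1,3-dioxolan-4-yl}hex-5-enoate | COC(=O)[C@H](O[Si](C)(C)C(C)(C)C)CC/C=C/[C@H]1OC(=O)O[C@@H]1[C@H](OCc2ccc(OC)cc2)CCC | intermediate
23 | methyl (2R,5E,7R,8S,9R)-2-[(tert-butyldimethylsilyl)oxy]-7,8-dihydroxy-9-[(4-methoxybenzyl)oxy]dodec-5-enoate | COC(=O)[C@H](O[Si](C)(C)C(C)(C)C)CC/C=C/[C@@H](O)[C@H](O)[C@H](OCc1ccc(OC)cc1)CCC | intermediate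
24 | methyl (2R,5E)-2-[(tert-butyldimethylsilyl)oxy]-6-{(4R,5R)-5-[(1R)-1-[(4-methoxybenzyl)oxy]butyl]-2,2-dimethyl-1,3-dioxolan-4-yl}hex-5-enoate | COC(=O)[C@H](O[Si](C)(C)C(C)(C)C)CC/C=C/[C@H]1OC(C)(C)O[C@@H]1[C@H](OCc2ccc(OC)cc2)CCC | intermediate
25 | methyl (2R,5E)-2-[(tert-butyldimethylsilyl)oxy]-6-{(4R,5R)-5-[(1R)-1-hydroxybutyl]-2,2-dimethyl-1,3-dioxolan-4-yl}hex-5-enoate | COC(=O)[C@H](O[Si](C)(C)C(C)(C)C)CC/C=C/[C@H]1OC(C)(C)O[C@@H]1[C@H](O)CCC | intermediate
26 | (2R,5E)-2-[(tert-butyldimethylsilyl)oxy]-6-{(4R,5R)-5-[(1R)-1-hydroxybutyl]-2,2-dimethyl-1,3-dioxolan-4-yl}hex-5-enoic acid | OC(=O)[C@H](O[Si](C)(C)C(C)(C)C)CC/C=C/[C@H]1OC(C)(C)O[C@@H]1[C@H](O)CCC | intermediate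
27 | mixed anhydride of 26 and 2-methyl-6-nitrobenzoic acid | Cc1cccc([N+](=O)[O-])c1C(=O)OC(=O)[C@H](O[Si](C)(C)C(C)(C)C)CC/C=C/[C@H]2OC(C)(C)O[C@@H]2[C@H](O)CCC | intermediate (not isolated)
28 | (3R,6E,8R,9R,10R)-3-[(tert-butyldimethylsilyl)oxy]-8,9-(isopropylidenedioxy)-10-propyl-3,4,5,8,9,10-hexahydro-2H-oxecin-2-one | CCC[C@H]1OC(=O)[C@H](O[Si](C)(C)C(C)(C)C)CC/C=C/[C@H]2OC(C)(C)O[C@H]12 | intermediate
29 | (3R,6E,8R,9R,10R)-3-hydroxy-8,9-(isopropylidenedioxy)-10-propyl-3,4,5,8,9,10-hexahydro-2H-oxecin-2-one | CCC[C@H]1OC(=O)[C@H](O)CC/C=C/[C@H]2OC(C)(C)O[C@H]12 | intermediate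
30 | (2E,4E)-hexa-2,4-dienedioic acid ((E,E)-muconic acid) | OC(=O)/C=C/C=C/C(=O)O | starting material
31 | (2E,4E)-6-tert-butoxy-6-oxohexa-2,4-dienoic acid | OC(=O)/C=C/C=C/C(=O)OC(C)(C)C | intermediate
32 | O-acylisourea of 31 and EDC | CCN=C(NCCCN(C)C)OC(=O)/C=C/C=C/C(=O)OC(C)(C)C | intermediate (not isolated)
33 | tert-butyl (3R,6E,8R,9R,10R)-8,9-(isopropylidenedioxy)-2-oxo-10-propyl-3,4,5,8,9,10-hexahydro-2H-oxecin-3-yl (2E,4E)-hexa-2,4-dienedioate | CCC[C@H]1OC(=O)[C@H](OC(=O)/C=C/C=C/C(=O)OC(C)(C)C)CC/C=C/[C@H]2OC(C)(C)O[C@H]12 | intermediate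
34 | (2E,4E)-6-{[(3R,6E,8R,9S,10R)-8,9-dihydroxy-2-oxo-10-propyl-3,4,5,8,9,10-hexahydro-2H-oxecin-3-yl]oxy}-6-oxohexa-2,4-dienoic acid | CCC[C@H]1OC(=O)[C@H](OC(=O)/C=C/C=C/C(=O)O)CC/C=C/[C@@H](O)[C@@H]1O | target

## Step count and least certain steps

Total step count: 22. Longest linear sequence: 17 steps (1 to 34 through steps 1–5, 10–19, 21 and 22).

**Step 13 (key step).** The most likely failure is incomplete convergence. The 6R epimer enters a stereochemical channel that first gives the E-cis or Z-trans carbonate, and it reaches 22 only if re-ionisation and face exchange on palladium are fast enough. A second failure is loss of CO2 before capture, with closure of the C9 alkoxide onto C6 of the cis-configured allyl (dihydrofuran) or β-hydride loss to a diene. A CO2 atmosphere would be the first adjustment.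

The fallback removes the dependence on convergence by making the 6S precursor alone. It sets out from 8 and 15 and returns at 22. The acetylide addition of step 10 is quenched with aqueous NH4Cl to give the propargylic alcohol F1. Dess–Martin oxidation gives the ynone F2. Transfer hydrogenation with RuCl[(S,S)-TsDPEN](p-cymene) in i-PrOH (TsDPEN = N-tosyl-1,2-diphenylethylenediamine) should give the (5S)-alcohol F3 by the usual model for alkynyl ketones. Methyl chloroformate and pyridine give the (5S)-carbonate F4, PPTS in methanol the C8 alcohol F5, and Lindlar reduction the single-epimer Z alkene F6. F6 should give 22 under the conditions of step 13 by plain double inversion.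

**Step 2.** The most likely failure is low conversion or transfer of isopropoxide in place of the benzylic alkoxide, because a weakly nucleophilic alcohol must compete within the titanium complex; self-etherification of the benzylic alcohol is a second drain.

The fallback uses a carboxylate nucleophile and adds the ether later. It sets out from 2 and returns at 3. Ti(OiPr)4 and benzoic acid open the epoxide at C3 to the benzoate diol F7. 2,2-Dimethoxypropane and PPTS give the acetonide benzoate F8. K2CO3 in methanol gives the alcohol F9. NaH and 4-methoxybenzyl chloride give the ether F10, and 80 % aqueous acetic acid releases 3.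

**Step 10.** The most likely failure is attack of the C6 alkoxide on the C2 methyl ester (δ-lactonisation) before the chloroformate traps it, or competing addition of the acetylide to the ester if the temperature drifts.

The fallback replaces the lithium acetylide by a neutral organochromium addition. It sets out from 8 (with 15) and returns at 19. N-Iodosuccinimide with catalytic AgNO3 converts 8 into the iodoalkyne F11. CrCl2 (divalent chromium) in THF should add it to 15 with full preference for the aldehyde, giving the alcohol F1 (the same compound as in the step 13 fallback). Methyl chloroformate and pyridine then give 19.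

**Step 18.** The most likely failure is intermolecular acylation (dimers, oligomers) outrunning closure, because the hindered C10 hydroxyl must reach the activated carboxyl across a ring stiffened by the trans-dioxolane and the E alkene.

The fallback activates the alcohol instead of the acid. It sets out from 25 and returns at 28. A Mitsunobu reaction with 4-nitrobenzoic acid (PPh3, diisopropyl azodicarboxylate) inverts C10 to the 4-nitrobenzoate F12. LiOH cleaves both esters to the (10S)-hydroxy acid F13. A Mitsunobu macrolactonisation under high dilution then closes the ring by carboxylate displacement at C10 with inversion, restoring 10R in 28.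

**Step 22.** The most likely failure is acid-induced acyl migration or translactonisation towards the freed C9 and C8 hydroxyls, or ionisation of the allylic C8–O bond, because the tert-butyl ester needs a strong acid.

The fallback separates the two unmaskings and frees the carboxyl without acid. It sets out from 29 (and 30) and returns at 34. Allyl bromide and KHCO3 in DMF convert 30 into the mono-allyl ester F14. Steglich coupling with 29 gives the allyl ester F15. 80 % aqueous acetic acid removes the acetal to give the diol F16. Pd(PPh3)4 with PhSiH3 then removes the allyl group to give 34.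

## Further compounds

F1 | step 13 | methyl (2R,8S,9R)-2-[(tert-butyldimethylsilyl)oxy]-5-hydroxy-9-[(4-methoxybenzyl)oxy]-8-[(triethylsilyl)oxy]dodec-6-ynoate (both C5 epimers) | COC(=O)[C@H](O[Si](C)(C)C(C)(C)C)CCC(O)C#C[C@H](O[Si](CC)(CC)CC)[C@H](OCc1ccc(OC)cc1)CCC
F2 | step 13 | methyl (2R,8S,9R)-2-[(tert-butyldimethylsilyl)oxy]-9-[(4-methoxybenzyl)oxy]-5-oxo-8-[(triethylsilyl)oxy]dodec-6-ynoate | COC(=O)[C@H](O[Si](C)(C)C(C)(C)C)CCC(=O)C#C[C@H](O[Si](CC)(CC)CC)[C@H](OCc1ccc(OC)cc1)CCC
F3 | step 13 | methyl (2R,5S,8S,9R)-2-[(tert-butyldimethylsilyl)oxy]-5-hydroxy-9-[(4-methoxybenzyl)oxy]-8-[(triethylsilyl)oxy]dodec-6-ynoate | COC(=O)[C@H](O[Si](C)(C)C(C)(C)C)CC[C@H](O)C#C[C@H](O[Si](CC)(CC)CC)[C@H](OCc1ccc(OC)cc1)CCC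
F4 | step 13 | methyl (2R,5S,8S,9R)-2-[(tert-butyldimethylsilyl)oxy]-5-[(methoxycarbonyl)oxy]-9-[(4-methoxybenzyl)oxy]-8-[(triethylsilyl)oxy]dodec-6-ynoate | COC(=O)[C@H](O[Si](C)(C)C(C)(C)C)CC[C@H](OC(=O)OC)C#C[C@H](O[Si](CC)(CC)CC)[C@H](OCc1ccc(OC)cc1)CCC
F5 | step 13 | methyl (2R,5S,8S,9R)-2-[(tert-butyldimethylsilyl)oxy]-8-hydroxy-5-[(methoxycarbonyl)oxy]-9-[(4-methoxybenzyl)oxy]dodec-6-ynoate | COC(=O)[C@H](O[Si](C)(C)C(C)(C)C)CC[C@H](OC(=O)OC)C#C[C@H](O)[C@H](OCc1ccc(OC)cc1)CCC
F6 | step 13 | methyl (2R,5S,6Z,8S,9R)-2-[(tert-butyldimethylsilyl)oxy]-8-hydroxy-5-[(methoxycarbonyl)oxy]-9-[(4-methoxybenzyl)oxy]dodec-6-enoate | COC(=O)[C@H](O[Si](C)(C)C(C)(C)C)CC[C@H](OC(=O)OC)/C=C\[C@H](O)[C@H](OCc1ccc(OC)cc1)CCC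
F7 | step 2 | (2S,3R)-1,2-dihydroxyhexan-3-yl benzoate | OC[C@H](O)[C@H](OC(=O)c1ccccc1)CCC
F8 | step 2 | (1R)-1-[(4S)-2,2-dimethyl-1,3-dioxolan-4-yl]butyl benzoate | CC1(C)OC[C@H](O1)[C@H](OC(=O)c2ccccc2)CCC
F9 | step 2 | (1R)-1-[(4S)-2,2-dimethyl-1,3-dioxolan-4-yl]butan-1-ol | CC1(C)OC[C@H](O1)[C@H](O)CCC
F10 | step 2 | (4S)-4-{(1R)-1-[(4-methoxybenzyl)oxy]butyl}-2,2-dimethyl-1,3-dioxolane | CC1(C)OC[C@H](O1)[C@H](OCc2ccc(OC)cc2)CCC
F11 | step 10 | (3S,4R)-1-iodo-4-[(4-methoxybenzyl)oxy]-3-[(triethylsilyl)oxy]hept-1-yne | IC#C[C@H](O[Si](CC)(CC)CC)[C@H](OCc1ccc(OC)cc1)CCC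
F12 | step 18 | methyl (2R,5E)-2-[(tert-butyldimethylsilyl)oxy]-6-{(4R,5R)-2,2-dimethyl-5-[(1S)-1-(4-nitrobenzoyloxy)butyl]-1,3-dioxolan-4-yl}hex-5-enoate | COC(=O)[C@H](O[Si](C)(C)C(C)(C)C)CC/C=C/[C@H]1OC(C)(C)O[C@@H]1[C@@H](OC(=O)c2ccc(cc2)[N+](=O)[O-])CCC
F13 | step 18 | (2R,5E)-2-[(tert-butyldimethylsilyl)oxy]-6-{(4R,5R)-5-[(1S)-1-hydroxybutyl]-2,2-dimethyl-1,3-dioxolan-4-yl}hex-5-enoic acid | OC(=O)[C@H](O[Si](C)(C)C(C)(C)C)CC/C=C/[C@H]1OC(C)(C)O[C@@H]1[C@@H](O)CCC
F14 | step 22 | (2E,4E)-6-(allyloxy)-6-oxohexa-2,4-dienoic acid | OC(=O)/C=C/C=C/C(=O)OCC=C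
F15 | step 22 | allyl (3R,6E,8R,9R,10R)-8,9-(isopropylidenedioxy)-2-oxo-10-propyl-3,4,5,8,9,10-hexahydro-2H-oxecin-3-yl (2E,4E)-hexa-2,4-dienedioate | CCC[C@H]1OC(=O)[C@H](OC(=O)/C=C/C=C/C(=O)OCC=C)CC/C=C/[C@H]2OC(C)(C)O[C@H]12
F16 | step 22 | allyl (3R,6E,8R,9S,10R)-8,9-dihydroxy-2-oxo-10-propyl-3,4,5,8,9,10-hexahydro-2H-oxecin-3-yl (2E,4E)-hexa-2,4-dienedioate | CCC[C@H]1OC(=O)[C@H](OC(=O)/C=C/C=C/C(=O)OCC=C)CC/C=C/[C@@H](O)[C@@H]1O
A1 | alternative 1 | (R)-α-acyloxy anilide of the C2–C13 chain: N-[2-(2,2-dimethoxyethyl)phenyl] amide at C2, mono-tert-butyl (E,E)-muconate ester at C3, (E)-C6=C7, 8,9-acetonide, 10-OTES | O=C(Nc1ccccc1CC(OC)OC)[C@H](OC(=O)/C=C/C=C/C(=O)OC(C)(C)C)CC/C=C/[C@H]2OC(C)(C)O[C@@H]2[C@H](O[Si](CC)(CC)CC)CCC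
A2 | alternative 1 | C3–C13 aldehyde: (E)-5-(2,2-dimethyl-1,3-dioxolan-4-yl)pent-4-enal carrying the 1-(triethylsilyloxy)butyl group on the dioxolane, configurations as in 24 | O=CCC/C=C/[C@H]1OC(C)(C)O[C@@H]1[C@H](O[Si](CC)(CC)CC)CCC
A3 | alternative 1 | 2-(2,2-dimethoxyethyl)phenyl isocyanide | COC(OC)Cc1ccccc1[N+]#[C-]
A4 | alternative 2 | 3-deoxy (E)-ten-membered lactone with C8 OTBS and C9 OPMB | CCC[C@H]1OC(=O)CCC/C=C/[C@@H](O[Si](C)(C)C(C)(C)C)[C@@H]1OCc2ccc(OC)cc2
A5 | alternative 2 | bicyclic lactol (C10 oxygen on the C2 ketone of a cyclohexanone) with C6 tributylstannyl trans to the C7 side chain, C8 OTBS, C9 OPMB, hemiketal centre left open | CCC[C@H]1OC2(O)CCC[C@@H]([Sn](CCCC)(CCCC)CCCC)[C@@H]2[C@@H](O[Si](C)(C)C(C)(C)C)[C@@H]1OCc1ccc(OC)cc1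
A6 | alternative 3 | ten-membered (E)-lactone with free C8 hydroxyl, C3 OPMB and C9 OTBS | CCC[C@H]1OC(=O)[C@H](OCc2ccc(OC)cc2)CC/C=C/[C@@H](O)[C@@H]1O[Si](C)(C)C(C)(C)C
A7 | alternative 3 | ester of (2R,5E)-6-iodo-2-[(4-methoxybenzyl)oxy]hex-5-enoic acid with the C10 hydroxyl of the C8 aldehyde bearing C9 OTBS | CCC[C@@H](OC(=O)[C@H](OCc1ccc(OC)cc1)CC/C=C/I)[C@@H](O[Si](C)(C)C(C)(C)C)C=O
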